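## The problem

The target is a daucane diester. Daucane numbering is used throughout: C1 is the quaternary ring-fusion carbon carrying a methyl group, C2–C3 are methylenes, C4 is the isopropyl carbinol, C5 the ring-fusion CH, C6 the veratrate carbinol, C7 a methylene, C8=C9 the methyl-bearing alkene and C10 the angelate carbinol. Ring A is the cyclopentane and ring B the cycloheptene, fused trans across C1–C5.

Five stereocentres must be set, (1S,4R,5S,6S,10R). The quaternary C1 and its neighbour C10 have no earlier centre to lean on and must be fixed absolutely. Once they exist, the C1 methyl can direct the proton at C5 and the isopropyl group at C4, and the C4 hydroxyl can direct the hydride at C6.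

Several groups are fragile. The angelate isomerises to the tiglate under basic or nucleophilic acylation conditions, and the C10 ester is allylic. The C4 tertiary alcohol sits β to the C6 oxygen, so any C6-ketone stage is open to retro-aldol cleavage and dehydration.

The seven carbons of ring B divide naturally into a three-carbon unit C6–C5–C1 and a four-carbon unit C7–C8–C9–C10. The first can be a cyclopentene (C5=C1, which is also ring A) carrying a carbenoid carbon C6. The second is a 3-methylbutadiene oxygenated at C10. A cyclopropanation/Cope sequence between them leaves the alkene at C8=C9, where the target has it, and forms the C1 quaternary centre and the C10 carbinol together.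

## Retrosynthesis

**Ester bonds.** The C10–O angeloyl bond of target 25 is cut last, to alcohol 22 and angelic acid 23 (activated as mixed anhydride 24), so that the isomerisable angelate meets no further reagent. The C6–O veratroyl bond is cut before it, from silyl ether 21 to diol 19 and 3,4-dimethoxybenzoyl chloride 20. With C10 still silylated and C4 tertiary, C6 is the only hydroxyl in 19 that can be acylated, so the two secondary alcohols need no further differentiation.

**C6–H bond.** Diol 19 is traced to β-hydroxy ketone 18. An undirected hydride would be expected to approach C6 from the face away from the angular methyl and give the wrong epimer. Delivery from boron bound to the C4 hydroxyl puts hydrogen on the methyl face and gives the required anti-1,3-diol. This is why the C4 carbinol must exist before the C6 carbinol is finally set.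

**C4–isopropyl bond.** Ketone 18 comes by oxidation from diol 17, and 17 from isopropyl addition to cyclopentanone 16. A C4/C6 diketone would be a 1,3-dicarbonyl and could not be alkylated at one carbonyl, so C6 is carried through this stage as an alcohol of either configuration (15, 16, 17). Hydroxy ketone 16 comes from ketal 15, and 15 from ketone 14 by reduction. The forward addition must go anti to the C1 methyl and must beat enolisation.

**C6–carboxyl bond.** Ketone 14 has one carbon fewer than the annulation product. Cutting the exocyclic C6–CO2H bond of unsaturated acid 11 by Curtius rearrangement (via acyl azide 12 and vinyl isocyanate 13) turns the enoate directly into the C6 ketone and creates C5–H next to it. This is shorter than reducing the enoate, hydroxylating, reducing again and cleaving a diol. It also leaves C5 adjacent to a carbonyl, where its configuration can be adjusted. Acid 11 comes from methyl ester 10.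

**Ring B (key disconnection).** Diene ester 10 is cut at C6–C7 and C1–C10 into diazo ester 6 and siloxydiene 8, by way of cis-divinylcyclopropane 9. Against closing ring B by aldol or metathesis on a preformed ring A, this cut builds the ring, the quaternary centre and the C10 carbinol in one operation from two achiral partners. The price is an extra carboxyl carbon on C6 and a demanding carbenoid whose vinyl terminus is fully substituted.

**Fragments.** Diazo ester 6 comes by diazo transfer from ester 5, and 5 from cyclopentenone 4 by ketalisation without alkene migration. Enone 4 is the aldol product of 1,4-diketone 3, made by Stetter addition of methyl 4-oxobutanoate 1 to methyl vinyl ketone 2. Diene 8 is the silyl dienol ether of 3-methylbut-2-enal 7.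

## Roads not taken

**Alternative 1:** Cut C1–C10 and C5–C6 without closing a ring. In the forward sense, 3-methylcyclopent-2-en-1-one A1 takes up the silyl-substituted alkenylaluminium A2 under Cu(OTf)2 and a chiral N-heterocyclic carbene ligand. The resulting aluminium enolate is trapped by 3,3-ethylenedioxybutanal A3 to give aldol A4.
- Merits: the quaternary C1 is set by a well-established catalytic conjugate addition on a cheap enone. The C4 carbonyl and C6 oxygen are in place from the first step, and no carbon has to be excised later.
- Weak points: ring B is still open. After unmasking C8 and converting the vinylsilane into a C10 carbonyl, the C8–C9 bond has to be made by a medium-ring aldol condensation. The C10 carbinol then comes from reduction of an enone next to the quaternary carbon, where hydride should arrive anti to the methyl and give the wrong epimer. The C6 configuration rests on an aluminium-enolate aldol of uncertain selectivity.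
- Comparison: this road is better on the quaternary centre and on early C4/C6 oxygenation. The chosen plan sets against it that ring B, the C8=C9 alkene and the C10 configuration all come from one stereospecific step.

**Alternative 2:** Cut C1–C2 in ring A. In the forward sense, BF3·OEt2 opens epoxy cyclobutanol A5 at the tertiary carbon while a cyclobutane carbon migrates, giving cyclopentanone A6.
- Merits: C1 and C10 are set together and stereospecifically, because migration is anti to the departing epoxide oxygen. The C10 oxygen is present from the start.
- Weak points: A6 contains only ring A. The whole of ring B and the C4, C5 and C6 centres remain to be built. The ketone sits at C5, so forming C5–C6 by carbonyl addition leaves an oxygen that must be removed, and C4 has no oxygen yet. Enantioselective epoxidation of the required trisubstituted enoate bearing a tertiary allylic alcohol is not a routine case.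
- Comparison: stereospecificity at C1/C10 is at least as good as in the chosen plan, but far more of the molecule is left to construct.

**Alternative 3:** Cut C1–C5, so that both rings arise from a decalin. (S)-Wieland–Miescher ketone A7 would be taken to the cis-fused diol monomesylate A8. KOtBu then triggers a semipinacol shift of C1 from C6 to C5, giving trans-fused hydroazulenone A9.
- Merits: C1 comes from a cheap enantiopure building block with no catalyst risk. The shift is stereospecific and delivers the trans fusion, the C4 isopropyl carbinol and the C6 ketone at once, which is the equivalent of compound 18 here.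
- Weak points: A8 needs a face-selective isopropyl addition, a face-selective dihydroxylation and a selective mesylation. The product is a β-hydroxy ketone formed under strong base. Ring B of A9 has neither the C8 methyl nor the C8=C9 alkene, and its C10 ketone must be reduced without a controlling element.
- Comparison: for C1, C4 and C5 this road is the more secure. The chosen plan sets against it that the C8 methyl, the alkene and the C10 carbinol arrive with the diene instead of over a long functionalisation of a saturated ring.

Key step: step 6

Assumption (remark on the chemistry): Rh2(R-DOSP)4 is taken to show with 6 the sense of induction that is general for donor/acceptor carbenoids and terminal alkenes. If the antipodal series formed, Rh2(S-DOSP)4 would be used with no other change.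

## Route

Step 1
Reactants: 1 methyl 4-oxobutanoate; 2 but-3-en-2-one (methyl vinyl ketone)
Product: 3 methyl 4,7-dioxooctanoate
Conditions: 3-benzyl-5-(2-hydroxyethyl)-4-methylthiazolium chloride (10 mol%), Et3N, EtOH, 80 °C
Reagents that add atoms: none
Why: Stetter reaction; the thiazolium carbene turns the aliphatic aldehyde into an acyl anion equivalent that adds 1,4 to the enone, the standard entry to 1,4-diketones.

Step 2
Reactants: 3 methyl 4,7-dioxooctanoate
Product: 4 methyl 2-(2-methyl-5-oxocyclopent-1-en-1-yl)acetate
Conditions: NaOMe, MeOH, 65 °C; then HCl/MeOH, rt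
Reagents that add atoms: none
Why: Intramolecular aldol condensation of a 1,4-diketone; under equilibrating base the enolate at C3 closes onto the methyl ketone and dehydration gives the tetrasubstituted 2,3-dialkylcyclopentenone, and the acidic methanol finish re-esterifies any carboxylate formed by the water of condensation.

Step 3
Reactants: 4 methyl 2-(2-methyl-5-oxocyclopent-1-en-1-yl)acetate
Product: 5 methyl 2-(7-methyl-1,4-dioxaspiro[4.4]non-6-en-6-yl)acetate
Conditions: (TMSOCH2)2, TMSOTf (5 mol%), CH2Cl2, −78 → −20 °C
Reagents that add atoms: 1,2-bis(trimethylsilyloxy)ethane, C[Si](C)(C)OCCO[Si](C)(C)C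
Why: Noyori ketalisation; the aprotic low-temperature conditions form the dioxolane under kinetic control, so the tetrasubstituted alkene is not expected to migrate as it can under protic acid at reflux.

Step 4
Reactants: 5 methyl 2-(7-methyl-1,4-dioxaspiro[4.4]non-6-en-6-yl)acetate
Product: 6 methyl 2-diazo-2-(7-methyl-1,4-dioxaspiro[4.4]non-6-en-6-yl)acetate
Conditions: p-ABSA, DBU, MeCN, 0 °C → rt
Reagents that add atoms: 4-acetamidobenzenesulfonyl azide, CC(=O)Nc1ccc(cc1)S(=O)(=O)N=[N+]=[N-]
Why: Regitz diazo transfer to a β,γ-unsaturated ester, the usual preparation of vinyldiazoacetates; the methylene is activated by both the ester and the alkene, and the ketal is untouched by DBU.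

Step 5
Reactants: 7 3-methylbut-2-enal
Product: 8 (E)-tert-butyldimethyl[(3-methylbuta-1,3-dien-1-yl)oxy]silane
Conditions: TBSOTf, Et3N, Et2O, 0 °C → rt
Reagents that add atoms: tert-butyldimethylsilyl trifluoromethanesulfonate, CC(C)(C)[Si](C)(C)OS(=O)(=O)C(F)(F)F
Why: O-silylation of the enal with γ-deprotonation (silyl dienol ether formation); either methyl group gives the same diene and the s-trans enal leads to the E enol ether.

Step 6
Reactants: 6 methyl 2-diazo-2-(7-methyl-1,4-dioxaspiro[4.4]non-6-en-6-yl)acetate; 8 (E)-tert-butyldimethyl[(3-methylbuta-1,3-dien-1-yl)oxy]silane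
Product: 10 hydroazulene diene ester (1S,10R): ring A with C4 ethylene ketal and C1 methyl; ring B with C5=C6 bearing CO2Me on C6 and C8=C9 bearing methyl on C8 and with C10 OTBS trans to the C1 methyl, via cis-divinylcyclopropane 9 (not isolated)
Conditions: Rh2(R-DOSP)4 (dirhodium tetrakis[(R)-N-(4-dodecylphenylsulfonyl)prolinate], 1 mol%), 8 (4 equiv), hexanes/PhCF3, −40 °C → rt, slow addition of 6; then PhMe, 80 °C
Reagents that add atoms: none
Why: The chiral divalent-rhodium dimer extrudes N2 from 6 to give a donor/acceptor (vinyl/ester) carbenoid, whose carbon C6 adds across the terminal C7=C8 bond of 8 in an asynchronous concerted cyclopropanation that places the cyclopentenyl group cis to the dienyl substituent and gives cis-divinylcyclopropane 9. Strain release then drives the [3,3] shift of 9 through the boat transition state open to cis-divinylcyclopropanes, forming C1–C10, breaking C6–C8 and leaving the C5=C6 and C8=C9 double bonds; this is the tandem cyclopropanation/Cope rearrangement (formal (4+3) annulation) known for vinyldiazoacetates with 1-oxygenated dienes. Ring B is thus closed not by an end-to-end cyclisation but by sigmatropic ring expansion of the three-membered ring, the C1–C10 bond forming intramolecularly and suprafacially on both vinyl groups. C1 and C10 arise together: the E enol ether and the ring-fixed C5=C1 geometry put the silyloxy group and C2 on the outside of the boat, so they finish cis and the C10 oxygen is trans to the C1 methyl, while the absolute sense comes from the carbenoid face that the prolinate ligands leave open during cyclopropanation. The step needs site selectivity for C7=C8 over the enol ether bond; the substrate secures it because the carbenoid needs an unsubstituted alkene terminus for its end-on approach, which the trans-disubstituted C9=C10 bond lacks, and because the fully substituted vinyl terminus of the carbenoid suppresses vinylogous attack. It also needs the two vinyl groups cis, which follows from the usual preference of the donor group for the side of the alkene's π-substituent. Because the C1 methyl points into the boat, rearrangement of 9 is expected to need warming, hence the heating before work-up.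

Step 7
Reactants: 10 hydroazulene diene ester (1S,10R)
Product: 11 hydroazulene diene carboxylic acid (1S,10R), the C6 carboxylic acid of 10
Conditions: KOH, MeOH/H2O, 70 °C; then 1 M HCl to pH 4, 0 °C
Reagents that add atoms: potassium hydroxide, [K+].[OH-]
Why: Saponification; the enoate has no γ-hydrogen (C1 is quaternary, C4 a ketal) so the diene cannot move into conjugation, and the hindered neopentylic TBS ether and the dioxolane tolerate hydroxide and a brief cold acidification.

Step 8
Reactants: 11 hydroazulene diene carboxylic acid (1S,10R)
Product: 14 trans-fused ketone (1S,5S,10R): C6 ketone, C5–H anti to the C1 methyl, C4 ethylene ketal, C8=C9, C10 OTBS, via acyl azide 12 (not isolated), via vinyl isocyanate 13 (not isolated)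
Conditions: DPPA, Et3N, PhMe, rt then 90 °C; 1 M NaOH, THF, 0 °C → rt; AcOH to pH 5; K2CO3 (cat.), MeOH, rt
Reagents that add atoms: water, O
Why: Curtius rearrangement of an α,β-unsaturated acid followed by hydrolysis of the vinyl isocyanate, a known one-carbon degradation to the ketone; hydroxide converts the isocyanate fully to carbamate before mild acid releases CO2 and ammonia, and C5 is protonated anti to the adjacent C1 methyl and can equilibrate next to the new carbonyl toward the trans-fused hydroazulen-6-one.

Step 9
Reactants: 14 trans-fused ketone (1S,5S,10R)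
Product: 15 C6 alcohol (1S,5S,10R), C4 ketal retained; C6 epimers, the 6R (β) alcohol expected to predominate, both carried on
Conditions: NaBH4, MeOH, 0 °C
Reagents that add atoms: none
Why: Borohydride reduction; it only masks C6 as a non-electrophilic alcohol for the C4 alkylation, so its facial outcome (hydride anti to the angular methyl) does not have to be controlled.

Step 10
Reactants: 15 C6 alcohol (1S,5S,10R)
Product: 16 hydroxy ketone (1S,5S,10R): C4 cyclopentanone, C6 alcohol (epimers), C10 OTBS
Conditions: PPTS, acetone/H2O, 40 °C
Reagents that add atoms: water, O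
Why: Mild acid hydrolysis of the dioxolane; PPTS is weak enough to spare the TBS ether and to limit dehydration of the β-hydroxy ketone and enolisation at C5.

Step 11
Reactants: 16 hydroxy ketone (1S,5S,10R)
Product: 17 diol (1S,4R,5S,10R): C4 tertiary alcohol cis to the C1 methyl with isopropyl on the opposite face, C6 alcohol (epimers), C10 OTBS
Conditions: iPrMgCl (4 equiv), CeCl3, THF, −78 → 0 °C
Reagents that add atoms: isopropylmagnesium chloride, CC(C)[Mg]Cl
Why: Organocerium-mediated Grignard addition, which suppresses enolisation and β-hydride reduction of the hindered ketone; the nucleophile should enter anti to the C1 methyl (cis-1,3 across ring A) and away from the predominantly β-oriented C6 alkoxide, setting C4 as R.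

Step 12
Reactants: 17 diol (1S,4R,5S,10R)
Product: 18 β-hydroxy ketone (1S,4R,5R,10R): C6 ketone, C4 tertiary alcohol, C10 OTBS (the C5 descriptor changes by priority only)
Conditions: Dess–Martin periodinane, CH2Cl2, 0 °C → rt
Reagents that add atoms: none
Why: Dess–Martin oxidation of the only secondary alcohol; the neutral to weakly acidic medium avoids retro-aldol cleavage of the tertiary aldol, and both C6 epimers converge on one ketone.

Step 13
Reactants: 18 β-hydroxy ketone (1S,4R,5R,10R)
Product: 19 diol (1S,4R,5S,6S,10R): C4 and C6 hydroxyls anti, C6 hydroxyl cis to H5, C10 OTBS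
Conditions: Me4NBH(OAc)3, MeCN/AcOH, −20 °C
Reagents that add atoms: none
Why: Hydroxyl-directed reduction with triacetoxyborohydride (Evans–Saksena type); boron bound to the C4 oxygen delivers hydride intramolecularly to the methyl-side face of the C6 carbonyl, giving the anti-1,3-diol and hence C6 as S, and the reagent leaves an undirected ketone essentially untouched.

Step 14
Reactants: 19 diol (1S,4R,5S,6S,10R); 20 3,4-dimethoxybenzoyl chloride
Product: 21 C6 veratrate (1S,4R,5S,6S,10R) with free C4 hydroxyl and C10 OTBS
Conditions: Et3N, DMAP (cat.), CH2Cl2, 0 °C → rt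
Reagents that add atoms: none
Why: DMAP-catalysed acylation; the secondary C6 hydroxyl is the only acylable one, since C4 is tertiary and C10 is silylated.

Step 15
Reactants: 21 C6 veratrate (1S,4R,5S,6S,10R)
Product: 22 C10 alcohol (1S,4R,5S,6S,10R): C6 veratrate, free C4 and C10 hydroxyls
Conditions: TBAF, AcOH, THF, 0 °C → rt
Reagents that add atoms: none
Why: Fluoride desilylation buffered with acetic acid, so that the aryl ester is neither cleaved nor moved; the anti-disposed tertiary C4 hydroxyl cannot accept the acyl group.

Step 16
Reactants: 22 C10 alcohol (1S,4R,5S,6S,10R); 23 angelic acid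
Product: 25 target, (1S,4R,5S,6S,10R)-10-angeloyloxy-6-(3,4-dimethoxybenzoyloxy)-4-hydroxydauc-8-ene, via angelic 2,4,6-trichlorobenzoic anhydride 24 (not isolated)
Conditions: 2,4,6-trichlorobenzoyl chloride, Et3N, PhMe, rt; then 22, 75 °C
Reagents that add atoms: none
Why: Yamaguchi-type esterification through the mixed anhydride without nucleophilic catalyst, the established way to angeloylate hindered secondary alcohols without Z to E isomerisation; the tertiary C4 hydroxyl does not react.

## Compound list

1 | methyl 4-oxobutanoate | COC(=O)CCC=O | starting material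
2 | but-3-en-2-one | CC(=O)C=C | starting material
3 | methyl 4,7-dioxooctanoate | COC(=O)CCC(=O)CCC(C)=O | intermediate
4 | methyl 2-(2-methyl-5-oxocyclopent-1-en-1-yl)acetate | COC(=O)CC1=C(C)CCC1=O | intermediate
5 | methyl 2-(7-methyl-1,4-dioxaspiro[4.4]non-6-en-6-yl)acetate | COC(=O)CC1=C(C)CCC12OCCO2 | intermediate
6 | methyl 2-diazo-2-(7-methyl-1,4-dioxaspiro[4.4]non-6-en-6-yl)acetate | COC(=O)C(=[N+]=[N-])C1=C(C)CCC12OCCO2 | intermediate
7 | 3-methylbut-2-enal | CC(C)=CC=O | starting material
8 | (E)-tert-butyldimethyl[(3-methylbuta-1,3-dien-1-yl)oxy]silane | C=C(C)/C=C/O[Si](C)(C)C(C)(C)C | intermediate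
9 | methyl (1S,2R)-2-[(E)-2-(tert-butyldimethylsilyloxy)ethenyl]-2-methyl-1-(7-methyl-1,4-dioxaspiro[4.4]non-6-en-6-yl)cyclopropane-1-carboxylate | COC(=O)[C@]1(C[C@]1(C)/C=C/O[Si](C)(C)C(C)(C)C)C1=C(C)CCC12OCCO2 | intermediate
10 | hydroazulene diene ester (1S,10R): C4 ethylene ketal, C5=C6 with CO2Me on C6, C8=C9, C10 OTBS | CC(C)(C)[Si](C)(C)O[C@@H]1C=C(C)CC(C(=O)OC)=C2[C@]1(C)CCC23OCCO3 | intermediate
11 | hydroazulene diene carboxylic acid (1S,10R) | CC(C)(C)[Si](C)(C)O[C@@H]1C=C(C)CC(C(=O)O)=C2[C@]1(C)CCC23OCCO3 | intermediate
12 | acyl azide of 11 (1S,10R) | CC(C)(C)[Si](C)(C)O[C@@H]1C=C(C)CC(C(=O)N=[N+]=[N-])=C2[C@]1(C)CCC23OCCO3 | intermediate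
13 | C6 vinyl isocyanate (1S,10R) | CC(C)(C)[Si](C)(C)O[C@@H]1C=C(C)CC(N=C=O)=C2[C@]1(C)CCC23OCCO3 | intermediate
14 | trans-fused C6 ketone with C4 ethylene ketal and C10 OTBS (1S,5S,10R) | CC(C)(C)[Si](C)(C)O[C@@H]1C=C(C)CC(=O)[C@@H]2[C@]1(C)CCC23OCCO3 | intermediate
15 | C6 alcohol with C4 ethylene ketal (1S,5S,10R; C6 epimers) | CC(C)(C)[Si](C)(C)O[C@@H]1C=C(C)CC(O)[C@@H]2[C@]1(C)CCC23OCCO3 | intermediate
16 | C4 ketone, C6 alcohol (1S,5S,10R; C6 epimers) | CC(C)(C)[Si](C)(C)O[C@@H]1C=C(C)CC(O)[C@@H]2[C@]1(C)CCC2=O | intermediate
17 | C4 isopropyl carbinol, C6 alcohol (1S,4R,5S,10R; C6 epimers) | CC(C)(C)[Si](C)(C)O[C@@H]1C=C(C)CC(O)[C@@H]2[C@]1(C)CC[C@@]2(O)C(C)C | intermediate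
18 | β-hydroxy ketone: C6 ketone, C4 isopropyl carbinol (1S,4R,5R,10R) | CC(C)(C)[Si](C)(C)O[C@@H]1C=C(C)CC(=O)[C@@H]2[C@]1(C)CC[C@@]2(O)C(C)C | intermediate
19 | 4,6-diol with C10 OTBS (1S,4R,5S,6S,10R) | CC(C)(C)[Si](C)(C)O[C@@H]1C=C(C)C[C@H](O)[C@@H]2[C@]1(C)CC[C@@]2(O)C(C)C | intermediate
20 | 3,4-dimethoxybenzoyl chloride | COc1ccc(C(=O)Cl)cc1OC | starting material
21 | C6 veratrate with C10 OTBS (1S,4R,5S,6S,10R) | CC(C)(C)[Si](C)(C)O[C@@H]1C=C(C)C[C@H](OC(=O)c2ccc(OC)c(OC)c2)[C@@H]2[C@]1(C)CC[C@@]2(O)C(C)C | intermediate
22 | C6 veratrate with free C10 hydroxyl (1S,4R,5S,6S,10R) | O[C@@H]1C=C(C)C[C@H](OC(=O)c2ccc(OC)c(OC)c2)[C@@H]2[C@]1(C)CC[C@@]2(O)C(C)C | intermediate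
23 | angelic acid, (Z)-2-methylbut-2-enoic acid | C/C=C(/C)C(=O)O | starting material
24 | angelic 2,4,6-trichlorobenzoic anhydride | C/C=C(/C)C(=O)OC(=O)c1c(Cl)cc(Cl)cc1Cl | intermediate
25 | CNP0142353.1, (1S,4R,5S,6S,10R)-10-angeloyloxy-6-(3,4-dimethoxybenzoyloxy)-4-hydroxydauc-8-ene | C/C=C(/C)C(=O)O[C@@H]1C=C(C)C[C@H](OC(=O)c2ccc(OC)c(OC)c2)[C@@H]2[C@]1(C)CC[C@@]2(O)C(C)C | target

## Step count and least certain steps

Total step count: 16. Longest linear sequence: 15 steps (steps 1–4 and 6–16); step 5 makes the second fragment.

**Step 6 (key step).**
- What may go wrong: loss of enantio- and diastereocontrol, because the vinyl group of the carbenoid is flanked by the ketal and the methyl and may twist out of conjugation, so that it acts less like a donor. The Cope rearrangement may stall at the cyclopropane because the C1 methyl points into the boat. Insertion of the carbenoid into a dioxolane C–H bond may compete.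
- Fallback: absolute control is moved from the catalyst to the ester. It sets out from compound 5. Saponification (LiOH) gives 2-(7-methyl-1,4-dioxaspiro[4.4]non-6-en-6-yl)acetic acid F1. Esterification with (R)-pantolactone (DCC, DMAP) gives the pantolactonyl ester F2, and diazo transfer (p-ABSA, DBU) gives the pantolactonyl diazo ester F3. Decomposition with achiral dirhodium tetraoctanoate, Rh2(O2CC7H15)4, in the presence of 8 should give the pantolactonyl divinylcyclopropane F4 and, after warming, the hydroazulene pantolactonyl ester F5, which can be purified as a single diastereomer. Hydrolysis with KOH comes back to the route at acid 11. α-Hydroxy-ester auxiliaries are an established means of directing vinylcarbenoid cyclopropanation. The pantolactone enantiomer that leads to the (1S,10R) series is the one to use; the (R)-lactone is drawn.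

**Step 8.**
- What may go wrong: incomplete hydrolysis of the hindered vinyl isocyanate or its diversion to ureas, and protonation or equilibration at C5 toward the cis-fused ketone.
- Fallback: C5 is set under kinetic control and the carbon is excised stepwise. It sets out from compound 10. Dissolving-metal conjugate reduction (Li, liquid NH3, t-BuOH, −78 °C) should give the saturated ester F6 with H5 anti to the methyl. Enolate hydroxylation (KN(SiMe3)2, then 2-(phenylsulfonyl)-3-phenyloxaziridine) gives the α-hydroxy ester F7, and LiAlH4 gives the 1,2-diol F8. NaIO4 cleavage comes back to the route at ketone 14.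

**Step 11.**
- What may go wrong: enolisation or β-hydride reduction of the hindered α-branched cyclopentanone instead of addition, retro-aldol opening through the C6 alkoxide, and epimerisation at C5.
- Fallback: an sp2 nucleophile without β-hydrogens is used. It sets out from compound 16. Isopropenylmagnesium bromide with CeCl3 should give the isopropenyl carbinol F9. Hydrogenation of its 1,1-disubstituted alkene with RhCl(PPh3)3 and H2, which leaves the trisubstituted ring alkene alone, comes back to the route at diol 17.

**Step 13.**
- What may go wrong: ligand exchange at the tertiary C4 hydroxyl may be too slow for hydride delivery, or acid may dehydrate the tertiary aldol.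
- Fallback: the hydride is tethered covalently. It sets out from compound 18. Silylation with chlorodimethylsilane and imidazole gives the C4 dimethylsilyl ether F10. SnCl4-catalysed intramolecular hydrosilylation at −78 °C should give the cyclic dimethylsilylene acetal F11 with hydrogen delivered to the same face. Methanolysis (K2CO3, MeOH) comes back to the route at diol 19.

**Step 16.**
- What may go wrong: isomerisation of the angeloyl unit to the tigloyl isomer during slow acylation of the neopentylic C10 alcohol.
- Fallback: the Z alkene is built on the ester. It sets out from compound 22. Acylation with 2-[bis(2,2,2-trifluoroethoxy)phosphoryl]propanoic acid (DCC, DMAP) gives the phosphonopropanoate F12. Still–Gennari olefination (KN(SiMe3)2, 18-crown-6, acetaldehyde, −78 °C) should give the Z-configured 2-methylbut-2-enoate and comes back to the route at target 25.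

## Further compounds

F1 | step 6 | 2-(7-methyl-1,4-dioxaspiro[4.4]non-6-en-6-yl)acetic acid | OC(=O)CC1=C(C)CCC12OCCO2
F2 | step 6 | (R)-pantolactonyl 2-(7-methyl-1,4-dioxaspiro[4.4]non-6-en-6-yl)acetate | CC1(C)COC(=O)[C@@H]1OC(=O)CC1=C(C)CCC12OCCO2
F3 | step 6 | (R)-pantolactonyl 2-diazo-2-(7-methyl-1,4-dioxaspiro[4.4]non-6-en-6-yl)acetate | CC1(C)COC(=O)[C@@H]1OC(=O)C(=[N+]=[N-])C1=C(C)CCC12OCCO2
F4 | step 6 | (R)-pantolactonyl ester analogue of divinylcyclopropane 9 | CC1(C)COC(=O)[C@@H]1OC(=O)[C@]1(C[C@]1(C)/C=C/O[Si](C)(C)C(C)(C)C)C1=C(C)CCC12OCCO2
F5 | step 6 | (R)-pantolactonyl ester analogue of hydroazulene diene ester 10 (1S,10R) | CC(C)(C)[Si](C)(C)O[C@@H]1C=C(C)CC(C(=O)O[C@H]3C(=O)OCC3(C)C)=C2[C@]1(C)CCC24OCCO4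
F6 | step 8 | saturated C6 methyl ester with H5 anti to the C1 methyl (1S,5R,10R; C6 epimers) | CC(C)(C)[Si](C)(C)O[C@@H]1C=C(C)CC(C(=O)OC)[C@@H]2[C@]1(C)CCC23OCCO3
F7 | step 8 | C6 α-hydroxy methyl ester (1S,5S,10R; C6 epimers) | CC(C)(C)[Si](C)(C)O[C@@H]1C=C(C)CC(O)(C(=O)OC)[C@@H]2[C@]1(C)CCC23OCCO3
F8 | step 8 | C6 hydroxy hydroxymethyl diol (1S,5S,10R; C6 epimers) | CC(C)(C)[Si](C)(C)O[C@@H]1C=C(C)CC(O)(CO)[C@@H]2[C@]1(C)CCC23OCCO3
F9 | step 11 | C4 isopropenyl carbinol, C6 alcohol (1S,4S,5S,10R; C6 epimers) | CC(C)(C)[Si](C)(C)O[C@@H]1C=C(C)CC(O)[C@@H]2[C@]1(C)CC[C@@]2(O)C(C)=C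
F10 | step 13 | C4 dimethylsilyl ether of β-hydroxy ketone 18 | CC(C)(C)[Si](C)(C)O[C@@H]1C=C(C)CC(=O)[C@@H]2[C@]1(C)CC[C@@]2(O[SiH](C)C)C(C)C
F11 | step 13 | cyclic 4,6-O-dimethylsilylene acetal of diol 19 | CC(C)(C)[Si](C)(C)O[C@@H]1C=C(C)C[C@H](O3)[C@@H]2[C@]1(C)CC[C@@]2(O[Si]3(C)C)C(C)C
F12 | step 16 | 10-O-{2-[bis(2,2,2-trifluoroethoxy)phosphoryl]propanoyl} ester of 22 | CC(C(=O)O[C@@H]1C=C(C)C[C@H](OC(=O)c2ccc(OC)c(OC)c2)[C@@H]2[C@]1(C)CC[C@@]2(O)C(C)C)P(=O)(OCC(F)(F)F)OCC(F)(F)F
A1 | alternative 1 | 3-methylcyclopent-2-en-1-one | CC1=CC(=O)CC1
A2 | alternative 1 | diisobutyl[1-(trimethylsilyl)ethenyl]aluminium | C=C([Si](C)(C)C)[Al](CC(C)C)CC(C)C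
A3 | alternative 1 | 3,3-ethylenedioxybutanal, 2-(2-methyl-1,3-dioxolan-2-yl)acetaldehyde | CC1(CC=O)OCCO1
A4 | alternative 1 | trans-2,3-disubstituted 3-methylcyclopentanone aldol with C6 carbinol, ketal-masked C8 and 1-(trimethylsilyl)ethenyl group on C1 | CC1(C[C@H](O)[C@H]2C(=O)CC[C@]2(C)C(=C)[Si](C)(C)C)OCCO1
A5 | alternative 2 | ethyl 3-(1-hydroxycyclobutyl)-3-methyloxirane-2-carboxylate (configuration as drawn) | CCOC(=O)[C@H]1O[C@]1(C)C1(O)CCC1
A6 | alternative 2 | ethyl 2-hydroxy-2-(1-methyl-2-oxocyclopentyl)acetate with C1 and C10 as in the target | O=C1CCC[C@]1(C)[C@H](O)C(=O)OCC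
A7 | alternative 3 | (S)-Wieland–Miescher ketone | C[C@]12CCC(=O)C=C1CCCC2=O
A8 | alternative 3 | cis-fused decalin with C10 ethylene ketal, C4 isopropyl carbinol, tertiary C6 hydroxyl and C5 mesylate | CC(C)[C@]1(O)CC[C@]2(C)C3(OCCO3)CCC[C@]2(O)[C@H]1OS(C)(=O)=O
A9 | alternative 3 | trans-fused hydroazulen-6-one with C4 isopropyl carbinol and C10 ethylene ketal | O1CCOC12CCCC(=O)[C@@H]3[C@]2(C)CC[C@@]3(O)C(C)C
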